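**Plan**

1. Ring A is the cyclohexenone (C1 ketone, C2 bearing the CH2 link, C3 enol carbon, C4 CH–OMe, C5 and C6 CH2); ring B is the cyclopentene. Retrosynthetic cuts, in order: the CH2–C2 bond between the rings; the C4–C5 bond of ring A; the CH2–ring B bond; the ring B–alkenyl bond.
2. Enabling feature: in ring A the methoxy carbon C4 is α to the C3 carbonyl, and its oxygen is 1,4 to the oxygen on C1 across C5–C6. A carbenoid at C4 can therefore take one OMe from a C1 dimethyl ketal (five-membered oxonium ylide O–C1–C2–C3–C4), and the C5=C6 vinyl group on C1 closes ring A by a [2,3] shift, leaving the other OMe as the C1 enol ether.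
3. Forward: ring A is made first from an acyclic diazoketone (steps 1–5). The (Z)-alkenyl iodide (steps 6–8) and ring B from linalool (steps 9–16) are joined to it in step 17, and step 18 unveils the dione.
4. Stereochemistry: C4 of ring A comes from the chiral dirhodium catalyst (step 4); C(Me)OH of ring B from (S)-linalool; the adjacent CH from CBS reduction (step 13) relayed by the suprafacial Still–Wittig shift (step 15); the Z alkene from trans-hydroalumination/iodination (step 6), kept through two couplings.

Key step: step 4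

Remark: (S)-(+)-linalool of high enantiomeric purity is taken as a commercial material.
Remark: the sense of induction in step 4 has to be found by trial; the enantiomer of Rh2(PTTL)4 (dirhodium tetrakis[N-phthaloyl-tert-leucinate]) that gives (S)-12 is used.
Remark: the target is drawn as one enol form of a 2-alkyl-1,3-dione; both enol forms are the same compound.

**Ring A (steps 1–5)**

Step 1
Reactants: 1 methoxyallene; 2 3-bromo-2-methylprop-1-ene
Product: 5 3,3-dimethoxy-5-methylhexa-1,5-diene, via 1-lithio-1-methoxyallene 3 (not isolated), via 3-methoxy-5-methylhexa-1,2,5-triene 4 (not isolated)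
Conditions: n-BuLi, THF, −40 °C; 2, −40 → 0 °C; then MeOH, CSA (0.1 equiv), 0 °C → rt
Reagents that add atoms: methanol, CO
Why: Alkylation of lithiated methoxyallene at C1 by the allylic bromide, then acid-catalysed addition of methanol to the alkoxyallene (protonation at the central carbon, capture of the 1-methoxyallyl cation at the oxygen-bearing carbon), should give the vinyl ketone dimethyl ketal without ever forming the free vinyl ketone.

Step 2
Reactants: 5 3,3-dimethoxy-5-methylhexa-1,5-diene
Product: 7 4,4-dimethoxyhex-5-en-2-one, via ozonide 6 (not isolated)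
Conditions: O3, CH2Cl2, −78 °C (Sudan Red 7B end point); then PPh3, −78 °C → rt
Reagents that add atoms: ozone, [O-][O+]=O
Why: Chemoselective ozonolysis with reductive work-up: the electron-richer 1,1-disubstituted alkene should react well ahead of the vinyl group, which is deactivated by the two oxygens on the neighbouring carbon.

Step 3
Reactants: 7 4,4-dimethoxyhex-5-en-2-one
Product: 9 1-diazo-4,4-dimethoxyhex-5-en-2-one, via trifluoroacetyl diketone 8 (not isolated)
Conditions: LiN(SiMe3)2 (LiHMDS), THF, −78 °C; CF3CO2CH2CF3; then MsN3, Et3N, H2O (1 equiv), MeCN, rt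
Reagents that add atoms: methanesulfonyl azide, CS(=O)(=O)N=[N+]=[N-]
Why: Detrifluoroacetylative Regitz diazo transfer: kinetic enolisation at the methyl group, Claisen trifluoroacetylation to 8 and diazo transfer with loss of the trifluoroacetyl group should give the terminal diazoketone while the ketal stays intact.

Step 4
Reactants: 9 1-diazo-4,4-dimethoxyhex-5-en-2-one
Product: 12 (S)-3,6-dimethoxycyclohex-2-en-1-one, via oxonium ylide 10 (not isolated), via (S)-3,6-dimethoxycyclohex-3-en-1-one 11 (not isolated)
Conditions: Rh2(PTTL)4 (1 mol %, whichever enantiomer gives the S ketone), toluene, 0 °C, slow addition of 9; then PPTS (5 mol %), CH2Cl2, rt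
Reagents that add atoms: none
Why: Proposed new method: the electrophilic rhodium carbenoid formed from 9 by loss of N2 (C1 = diazo carbon, C4 = ketal carbon, C6 = vinyl CH2) should be trapped by one of the two enantiotopic methoxy oxygens to give the five-membered oxonium ylide 10 (ring O–C1–C2–C3–C4), which rearranges by a suprafacial [2,3]-sigmatropic shift in which C1 bonds to C6 while the O–C4 bond breaks. The closest known reaction types are the ring-expanding [2,3] shift of cyclic oxonium ylides from γ-alkoxy diazoketones whose ether carbon also carries a vinyl group, and ylide formation with discrimination of enantiotopic acetal oxygens under chiral dirhodium carboxylates or carboxamidates; their union on an acyclic dimethyl ketal is the untested part. The oxonium ring closes by attack of oxygen on the carbenoid carbon and is at once expanded to the six-membered carbocycle through a bridged five-centre transition state (7-oxabicyclo[2.2.1]heptene-like), the oxygen leaving the ring as the OMe group of the new stereocentre while the second methoxy group stays as the enol ether of 11, which PPTS moves into conjugation to give the regiodefined vinylogous ester 12. The configuration of the new CH(OMe) centre is set by the chiral catalyst: its choice between the two methoxy groups fixes the face of the planar ylide carbon over which the vinyl group lies, and the concerted shift transfers this to carbon as C4 becomes sp2. The step needs ylide formation to outrun cyclopropanation of the vinyl group, and the [2,3] shift to outrun the [1,2] shift and ionisation of the ketal-derived ylide: two ether oxygens placed for a five-membered ylide and a vinyl group made electron-poor by the geminal oxygens favour the former, and the allowed five-centre path to an unstrained cyclohexene (the [1,2] shift would give a cyclobutanone), a non-polar solvent and low temperature favour the latter.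

Step 5
Reactants: 12 (S)-3,6-dimethoxycyclohex-2-en-1-one
Product: 13 (S)-2-iodo-3,6-dimethoxycyclohex-2-en-1-one
Conditions: NIS, CH2Cl2, 0 °C → rt, dark
Reagents that add atoms: N-iodosuccinimide, O=C1CCC(=O)N1I
Why: Electrophilic iodination at the nucleophilic α-carbon (C2) of the vinylogous ester is the usual entry to 2-iodo-3-alkoxyenones and should not touch the C6 stereocentre.

**(Z)-Alkenyl iodide (steps 6–8)**

Step 6
Reactants: 14 but-2-yn-1-ol
Product: 16 (Z)-3-iodobut-2-en-1-ol, via cyclic alkenylaluminate 15 (not isolated)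
Conditions: Red-Al (NaAlH2(OCH2CH2OMe)2), THF, 0 °C → rt; then I2, THF, −78 → 0 °C
Reagents that add atoms: iodine, II
Why: Alkoxide-directed trans-hydroalumination of the propargylic alcohol and iodinolysis of the C–Al bond with retention should fix the Z geometry (I cis to CH2OH).

Step 7
Reactants: 16 (Z)-3-iodobut-2-en-1-ol
Product: 17 (Z)-1-bromo-3-iodobut-2-ene
Conditions: CBr4, PPh3, CH2Cl2, 0 °C
Reagents that add atoms: carbon tetrabromide, BrC(Br)(Br)Br
Why: Appel bromination of the primary allylic alcohol under neutral conditions should proceed without allylic transposition or loss of alkene geometry.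

Step 8
Reactants: 17 (Z)-1-bromo-3-iodobut-2-ene; 18 2-methylprop-1-en-1-ylmagnesium bromide
Product: 19 (Z)-2-iodo-6-methylhepta-2,5-diene
Conditions: CuI (10 mol %), THF, −30 → 0 °C
Reagents that add atoms: none
Why: Copper-catalysed SN2 coupling of the alkenyl Grignard reagent with the primary allylic bromide should leave the alkenyl iodide alone at low temperature, the SN2′ position being fully substituted.

**Ring B (steps 9–16)**

Step 9
Reactants: 20 (S)-(+)-linalool
Product: 22 (S)-triethyl[(1-methylcyclopent-2-en-1-yl)oxy]silane, via (S)-1-methylcyclopent-2-en-1-ol 21 (not isolated)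
Conditions: second-generation Hoveyda–Grubbs catalyst (0.5 mol %), CH2Cl2, 40 °C; then 2,6-lutidine, TESOTf, 0 °C
Reagents that add atoms: triethylsilyl trifluoromethanesulfonate, CC[Si](CC)(CC)OS(=O)(=O)C(F)(F)F
Why: Ring-closing metathesis of the 1,6-diene expels isobutene and leaves the tertiary carbinol stereocentre (the later C(Me)OH of ring B) untouched, and the volatile alcohol is silylated in the same flask.

Step 10
Reactants: 22 (S)-triethyl[(1-methylcyclopent-2-en-1-yl)oxy]silane
Product: 23 (S)-4-methyl-4-[(triethylsilyl)oxy]cyclopent-2-en-1-one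
Conditions: Rh2(cap)4 (dirhodium tetracaprolactamate, 1 mol %), t-BuOOH (5 equiv), K2CO3, CH2Cl2, rt
Reagents that add atoms: tert-butyl hydroperoxide, CC(C)(C)OO
Why: Dirhodium-catalysed allylic oxidation with t-BuOOH should oxidise the only allylic CH2, at the end of the allyl system remote from the quaternary carbon, to the enone.

Step 11
Reactants: 23 (S)-4-methyl-4-[(triethylsilyl)oxy]cyclopent-2-en-1-one
Product: 24 (S)-2-iodo-4-methyl-4-[(triethylsilyl)oxy]cyclopent-2-en-1-one
Conditions: I2, pyridine, CH2Cl2, 0 °C → rt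
Reagents that add atoms: iodine, II
Why: α-Iodination of the enone by the iodine/pyridine addition–elimination sequence is standard for 4-silyloxycyclopentenones.

Step 12
Reactants: 19 (Z)-2-iodo-6-methylhepta-2,5-diene; 24 (S)-2-iodo-4-methyl-4-[(triethylsilyl)oxy]cyclopent-2-en-1-one
Product: 27 (S)-4-methyl-2-[(2Z)-6-methylhepta-2,5-dien-2-yl]-4-[(triethylsilyl)oxy]cyclopent-2-en-1-one, via alkenyllithium 25 (not isolated), via alkenylzinc chloride 26 (not isolated)
Conditions: 19, t-BuLi (2 equiv), Et2O, −78 °C; ZnCl2, THF, −78 → 0 °C; then 24, Pd(PPh3)4 (5 mol %), THF, rt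
Reagents that add atoms: none
Why: Negishi coupling: iodine–lithium exchange, transmetalation to zinc and Pd-catalysed coupling with the α-iodoenone all proceed with retention at the alkene, so the (Z)-trisubstituted side-chain alkene should be carried over intact.

Step 13
Reactants: 27 (S)-4-methyl-2-[(2Z)-6-methylhepta-2,5-dien-2-yl]-4-[(triethylsilyl)oxy]cyclopent-2-en-1-one
Product: 29 (1R,4S)-4-methyl-2-[(2Z)-6-methylhepta-2,5-dien-2-yl]cyclopent-2-ene-1,4-diol, via silyl ether alcohol 28 (not isolated)
Conditions: (S)-Me-CBS (20 mol %), catecholborane, toluene, −78 °C; MeOH; then TBAF, THF, 0 °C → rt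
Reagents that add atoms: none
Why: Corey–Bakshi–Shibata reduction with the 2-substituted olefinic carbon as the large group should give the (1R) alcohol, cis to the silyloxy group (hydride anti to OTES, so catalyst and substrate agree; the (R)-catalyst is used if the sense proves opposite), and fluoride then frees the tertiary alcohol.

Step 14
Reactants: 29 (1R,4S)-4-methyl-2-[(2Z)-6-methylhepta-2,5-dien-2-yl]cyclopent-2-ene-1,4-diol; 30 tributyl(iodomethyl)stannane
Product: 31 (1S,4R)-1-methyl-3-[(2Z)-6-methylhepta-2,5-dien-2-yl]-4-[(tributylstannyl)methoxy]cyclopent-2-en-1-ol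
Conditions: KH (1.2 equiv), 18-crown-6 (cat.), THF, 0 °C → rt
Reagents that add atoms: none
Why: Williamson etherification should take place at the more acidic, less hindered secondary allylic alkoxide and not at the tertiary one, and removing the silyl group beforehand excludes base-induced 1,3-silyl migration.

Step 15
Reactants: 31 (1S,4R)-1-methyl-3-[(2Z)-6-methylhepta-2,5-dien-2-yl]-4-[(tributylstannyl)methoxy]cyclopent-2-en-1-ol
Product: 33 (1S,2S)-2-(hydroxymethyl)-1-methyl-3-[(2Z)-6-methylhepta-2,5-dien-2-yl]cyclopent-3-en-1-ol, via dilithio ether 32 (not isolated)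
Conditions: n-BuLi (2.5 equiv), THF, −78 → −40 °C
Reagents that add atoms: none
Why: Still–Wittig [2,3]-sigmatropic rearrangement: tin–lithium exchange gives the α-alkoxy carbanion, which bonds suprafacially to the far alkene carbon on the face that carried the C–O bond, so the new CH2OH should be cis to the tertiary OH while the ring double bond moves into conjugation with the side-chain alkene.

Step 16
Reactants: 33 (1S,2S)-2-(hydroxymethyl)-1-methyl-3-[(2Z)-6-methylhepta-2,5-dien-2-yl]cyclopent-3-en-1-ol
Product: 34 (1S,2R)-2-(iodomethyl)-1-methyl-3-[(2Z)-6-methylhepta-2,5-dien-2-yl]cyclopent-3-en-1-ol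
Conditions: I2, PPh3, imidazole, CH2Cl2, 0 °C
Reagents that add atoms: iodine, II
Why: Appel-type iodination is selective for the primary alcohol, and the hindered tertiary alcohol should not react.

**Union and unveiling (steps 17–18)**

Step 17
Reactants: 34 (1S,2R)-2-(iodomethyl)-1-methyl-3-[(2Z)-6-methylhepta-2,5-dien-2-yl]cyclopent-3-en-1-ol; 13 (S)-2-iodo-3,6-dimethoxycyclohex-2-en-1-one
Product: 37 (6S)-2-{[(1R,5S)-5-hydroxy-5-methyl-2-[(2Z)-6-methylhepta-2,5-dien-2-yl]cyclopent-2-en-1-yl]methyl}-3,6-dimethoxycyclohex-2-en-1-one, via dilithio compound 35 (not isolated), via lithium borinate 36 (not isolated)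
Conditions: 34, t-BuLi (3 equiv), Et2O, −78 °C; B-OMe-9-BBN, THF, −78 °C → rt; then 13, Pd(dppf)Cl2 (5 mol %), AsPh3, K3PO4 (aq), DMF, rt
Reagents that add atoms: none
Why: B-alkyl Suzuki–Miyaura coupling: deprotonation of the alcohol and iodine–lithium exchange, capture by B-methoxy-9-BBN and Pd-catalysed coupling of the borinate with the α-iodo vinylogous ester should join the two halves at the CH2–C2 bond without touching a stereocentre.

Step 18
Reactants: 37 (6S)-2-{[(1R,5S)-5-hydroxy-5-methyl-2-[(2Z)-6-methylhepta-2,5-dien-2-yl]cyclopent-2-en-1-yl]methyl}-3,6-dimethoxycyclohex-2-en-1-one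
Product: 38 (4S)-3-hydroxy-2-{[(1R,5S)-5-hydroxy-5-methyl-2-[(2Z)-6-methylhepta-2,5-dien-2-yl]cyclopent-2-en-1-yl]methyl}-4-methoxycyclohex-2-en-1-one
Conditions: 1 M HCl (aq), THF, 0 °C → rt
Reagents that add atoms: water, O
Why: Mild acid hydrolysis of the methyl vinylogous ester (conjugate addition of water, loss of methanol) should unveil the 2-alkyl-1,3-dione, which is the target in its enol form.

**Compound list**

1 | methoxyallene (1-methoxypropa-1,2-diene) | COC=C=C | starting material
2 | 3-bromo-2-methylprop-1-ene | CC(=C)CBr | starting material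
3 | 1-lithio-1-methoxyallene | [Li]C(OC)=C=C | intermediate
4 | 3-methoxy-5-methylhexa-1,2,5-triene | C=C=C(OC)CC(C)=C | intermediate
5 | 3,3-dimethoxy-5-methylhexa-1,5-diene | C=CC(OC)(OC)CC(C)=C | intermediate
6 | 3-(2,2-dimethoxybut-3-en-1-yl)-3-methyl-1,2,4-trioxolane (ozonide, racemic) | CC1(CC(OC)(OC)C=C)OCOO1 | intermediate
7 | 4,4-dimethoxyhex-5-en-2-one | CC(=O)CC(OC)(OC)C=C | intermediate
8 | 1,1,1-trifluoro-6,6-dimethoxyoct-7-ene-2,4-dione | O=C(CC(=O)CC(OC)(OC)C=C)C(F)(F)F | intermediate
9 | 1-diazo-4,4-dimethoxyhex-5-en-2-one | [N-]=[N+]=CC(=O)CC(OC)(OC)C=C | intermediate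
10 | (5S)-5-ethenyl-5-methoxy-1-methyl-3-oxooxolan-1-ium-2-ide (oxonium ylide) | C[O+]1[CH-]C(=O)C[C@@]1(OC)C=C | intermediate
11 | (S)-3,6-dimethoxycyclohex-3-en-1-one | CO[C@H]1CC=C(OC)CC1=O | intermediate
12 | (S)-3,6-dimethoxycyclohex-2-en-1-one | CO[C@H]1CCC(OC)=CC1=O | intermediate
13 | (S)-2-iodo-3,6-dimethoxycyclohex-2-en-1-one | CO[C@H]1CCC(OC)=C(I)C1=O | intermediate
14 | but-2-yn-1-ol | CC#CCO | starting material
15 | sodium 2,2-bis(2-methoxyethoxy)-3-methyl-2,5-dihydro-1,2-oxaaluminol-2-uide (cyclic alkenylaluminate) | [Na+].CC1=CCO[Al-]1(OCCOC)OCCOC | intermediate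
16 | (Z)-3-iodobut-2-en-1-ol | C/C(I)=C/CO | intermediate
17 | (Z)-1-bromo-3-iodobut-2-ene | C/C(I)=C/CBr | intermediate
18 | 2-methylprop-1-en-1-ylmagnesium bromide | CC(C)=C[Mg]Br | starting material
19 | (Z)-2-iodo-6-methylhepta-2,5-diene | C/C(I)=C/CC=C(C)C | intermediate
20 | (S)-(+)-linalool, (3S)-3,7-dimethylocta-1,6-dien-3-ol | C=C[C@@](C)(O)CCC=C(C)C | starting material
21 | (S)-1-methylcyclopent-2-en-1-ol | C[C@@]1(O)C=CCC1 | intermediate
22 | (S)-triethyl[(1-methylcyclopent-2-en-1-yl)oxy]silane | C[C@@]1(O[Si](CC)(CC)CC)C=CCC1 | intermediate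
23 | (S)-4-methyl-4-[(triethylsilyl)oxy]cyclopent-2-en-1-one | C[C@@]1(O[Si](CC)(CC)CC)C=CC(=O)C1 | intermediate
24 | (S)-2-iodo-4-methyl-4-[(triethylsilyl)oxy]cyclopent-2-en-1-one | C[C@@]1(O[Si](CC)(CC)CC)C=C(I)C(=O)C1 | intermediate
25 | [(2E)-6-methylhepta-2,5-dien-2-yl]lithium (Li cis to the CH2 group) | C/C([Li])=C/CC=C(C)C | intermediate
26 | chloro[(2Z)-6-methylhepta-2,5-dien-2-yl]zinc | C/C([Zn]Cl)=C/CC=C(C)C | intermediate
27 | (S)-4-methyl-2-[(2Z)-6-methylhepta-2,5-dien-2-yl]-4-[(triethylsilyl)oxy]cyclopent-2-en-1-one | C[C@@]1(O[Si](CC)(CC)CC)C=C(/C(C)=C\CC=C(C)C)C(=O)C1 | intermediate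
28 | (1R,4S)-4-methyl-2-[(2Z)-6-methylhepta-2,5-dien-2-yl]-4-[(triethylsilyl)oxy]cyclopent-2-en-1-ol | C[C@@]1(O[Si](CC)(CC)CC)C=C(/C(C)=C\CC=C(C)C)[C@H](O)C1 | intermediate
29 | (1R,4S)-4-methyl-2-[(2Z)-6-methylhepta-2,5-dien-2-yl]cyclopent-2-ene-1,4-diol | C[C@@]1(O)C=C(/C(C)=C\CC=C(C)C)[C@H](O)C1 | intermediate
30 | tributyl(iodomethyl)stannane | CCCC[Sn](CCCC)(CCCC)CI | starting material
31 | (1S,4R)-1-methyl-3-[(2Z)-6-methylhepta-2,5-dien-2-yl]-4-[(tributylstannyl)methoxy]cyclopent-2-en-1-ol | C[C@@]1(O)C=C(/C(C)=C\CC=C(C)C)[C@H](OC[Sn](CCCC)(CCCC)CCCC)C1 | intermediate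
32 | lithium (1S,4R)-4-(lithiomethoxy)-1-methyl-3-[(2Z)-6-methylhepta-2,5-dien-2-yl]cyclopent-2-en-1-olate | C[C@@]1(O[Li])C=C(/C(C)=C\CC=C(C)C)[C@H](OC[Li])C1 | intermediate
33 | (1S,2S)-2-(hydroxymethyl)-1-methyl-3-[(2Z)-6-methylhepta-2,5-dien-2-yl]cyclopent-3-en-1-ol | OC[C@@H]1C(/C(C)=C\CC=C(C)C)=CC[C@]1(C)O | intermediate
34 | (1S,2R)-2-(iodomethyl)-1-methyl-3-[(2Z)-6-methylhepta-2,5-dien-2-yl]cyclopent-3-en-1-ol | IC[C@@H]1C(/C(C)=C\CC=C(C)C)=CC[C@]1(C)O | intermediate
35 | lithium (1S,2R)-2-(lithiomethyl)-1-methyl-3-[(2Z)-6-methylhepta-2,5-dien-2-yl]cyclopent-3-en-1-olate | [Li]C[C@@H]1C(/C(C)=C\CC=C(C)C)=CC[C@]1(C)O[Li] | intermediate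
36 | lithium B-methoxy-B-alkyl-9-borabicyclo[3.3.1]nonane borinate formed from 35 | [Li+].CO[B-]1(C[C@@H]2C(/C(C)=C\CC=C(C)C)=CC[C@]2(C)O[Li])C3CCCC1CCC3 | intermediate
37 | (6S)-2-{[(1R,5S)-5-hydroxy-5-methyl-2-[(2Z)-6-methylhepta-2,5-dien-2-yl]cyclopent-2-en-1-yl]methyl}-3,6-dimethoxycyclohex-2-en-1-one | CO[C@H]1CCC(OC)=C(C[C@@H]2C(/C(C)=C\CC=C(C)C)=CC[C@]2(C)O)C1=O | intermediate
38 | (4S)-3-hydroxy-2-{[(1R,5S)-5-hydroxy-5-methyl-2-[(2Z)-6-methylhepta-2,5-dien-2-yl]cyclopent-2-en-1-yl]methyl}-4-methoxycyclohex-2-en-1-one | CO[C@H]1CCC(=O)C(C[C@@H]2C(/C(C)=C\CC=C(C)C)=CC[C@]2(C)O)=C1O | target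

**Step count and risks**

Total: 18 steps. Longest linear sequence: 10 steps (steps 9–18 from (S)-linalool; the branch from but-2-yn-1-ol through steps 6–8 and 12–18 is equally long).

Step 4 (labelled). The carbenoid may add to the vinyl group (cyclopropanation) instead of forming the ylide. The ketal-derived ylide may ionise before it rearranges, which would erase the stereochemical information. The catalyst may also fail to tell the two methoxy groups apart. The fallback uses known chemistry without a carbene and replaces the path 1 → 12. In place of diazoketone 9 it sets out from commercial 3-methoxycyclohex-2-en-1-one F1 and it comes back to the route at 12. Mn(OAc)3-mediated α′-acetoxylation (benzene, reflux) gives racemic 4-methoxy-2-oxocyclohex-3-en-1-yl acetate F2. Lipase-mediated kinetic resolution (enzymatic hydrolysis in phosphate buffer, enzyme chosen for the (S) alcohol) gives (S)-6-hydroxy-3-methoxycyclohex-2-en-1-one F3. O-methylation with MeI and Ag2O then gives 12.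

Step 17. Exchange and borinate formation may be incomplete beside the lithium alkoxide, and transmetalation of the β-branched primary alkyl group next to a quaternary carbon may be slow, so that protodeboronation or β-hydride elimination takes over. The fallback is a nickel-catalysed reductive cross-electrophile coupling, which needs no organolithium or organoboron compound. It sets out from 34 and 13, which are coupled directly with NiCl2(dme), 4,4′-di-tert-butyl-2,2′-bipyridine and Mn powder in DMA. It tolerates the free tertiary alcohol, makes no new compound (F0) and comes back at 37.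

Step 18. Under acid the tertiary hydroxyl may add to the activated vinylogous ester or to the dione and close a six-membered enol ether, or the tertiary alcohol may ionise and dehydrate. The fallback exchanges the methyl enol ether for a fluoride-labile one, so that the dione is set free as its enolate under basic conditions. It sets out from 12 and comes back at the target 38. Acid-catalysed exchange of 12 with 2-(trimethylsilyl)ethanol (PPTS, benzene, removal of MeOH) gives (S)-6-methoxy-3-[2-(trimethylsilyl)ethoxy]cyclohex-2-en-1-one F4. NIS gives (S)-2-iodo-6-methoxy-3-[2-(trimethylsilyl)ethoxy]cyclohex-2-en-1-one F5. Coupling with 34 under the conditions of step 17 gives (6S)-2-{[(1R,5S)-5-hydroxy-5-methyl-2-[(2Z)-6-methylhepta-2,5-dien-2-yl]cyclopent-2-en-1-yl]methyl}-6-methoxy-3-[2-(trimethylsilyl)ethoxy]cyclohex-2-en-1-one F6. TBAF in THF then fragments the silylethyl group, and work-up at pH 5 gives 38.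

Further compounds
F1 | step 4 | 3-methoxycyclohex-2-en-1-one (commercial) | COC1=CC(=O)CCC1
F2 | step 4 | racemic 4-methoxy-2-oxocyclohex-3-en-1-yl acetate | CC(=O)OC1CCC(OC)=CC1=O
F3 | step 4 | (S)-6-hydroxy-3-methoxycyclohex-2-en-1-one | O[C@H]1CCC(OC)=CC1=O
F0 | step 17 | none | none
F4 | step 18 | (S)-6-methoxy-3-[2-(trimethylsilyl)ethoxy]cyclohex-2-en-1-one | CO[C@H]1CCC(OCC[Si](C)(C)C)=CC1=O
F5 | step 18 | (S)-2-iodo-6-methoxy-3-[2-(trimethylsilyl)ethoxy]cyclohex-2-en-1-one | CO[C@H]1CCC(OCC[Si](C)(C)C)=C(I)C1=O
F6 | step 18 | (6S)-2-{[(1R,5S)-5-hydroxy-5-methyl-2-[(2Z)-6-methylhepta-2,5-dien-2-yl]cyclopent-2-en-1-yl]methyl}-6-methoxy-3-[2-(trimethylsilyl)ethoxy]cyclohex-2-en-1-one | CO[C@H]1CCC(OCC[Si](C)(C)C)=C(C[C@@H]2C(/C(C)=C\CC=C(C)C)=CC[C@]2(C)O)C1=O
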